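**Retrosynthetic overview**

1. The aldehyde and the oxirane are unmasked last (C15–CH2OPMB → CHO; C12 ketone → spiro-oxirane by Corey–Chaykovsky), so the real problem is the bicyclo[9.3.1]pentadeca-3,7-diene: a cyclohexane (C1, C11–C15) whose trans bonds at C1 and C11 are bridged by the nine-carbon chain C2–C10 through a twelve-membered ring.
2. Enabling feature: C5–C6 is the central CH2–CH2 bond of the skipped (3Z,7Z)-1,5-diene in that twelve-membered ring. Both atoms are primary allylic carbons (C5 on C4(Me)=C3, C6 on C7=C8(Me)), so C6 can carry a sulfone-stabilised carbanion and C5 a bromide, and this one bond lies in both the twelve- and the fourteen-membered circuit.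
3. Key disconnection C5–C6: intramolecular allyl sulfone alkylation of a monocyclic cyclohexane with two trans arms. It removes the only bridge of the bicycle in one step, carries both (Z)-alkenes in unchanged, and is followed by Pd/hydride desulfonylation.
4. Cyclohexane stereotriad by relay: C1 by RAMP-hydrazone allylation of 1,4-dioxaspiro[4.5]decan-7-one, quaternary C15 by anti cuprate addition to the derived 3-(PMBOCH2)-enone, C11 by alkylation of the regiodefined enolate. The arms come from a Still–Gennari olefination (C2–C5) and from (Z)-3-methylpent-2-en-4-yn-1-ol (C6–C10).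
5. Ring order: six-membered ring (bought) → twelve-membered ring (step 21) → oxirane (step 24).

Key step: step 21

Remark: locants C1–C15 in the text are those of the bicyclo[9.3.1]pentadecane name of the target (C1 and C11 bridgeheads, C15 the quaternary one-carbon bridge, C12 the spiro carbon).
Remark: compounds 1, 2, 7, 13, 14, 16, 17 and 25 are assumed to be purchasable; centres that are destroyed later (C=N geometry of 18–20, carbinol carbon of 23, sulfonyl-bearing carbon of 37) are not controlled.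

**Route**

Step 1
Reactants: 1 2-[(tert-butyldimethylsilyl)oxy]acetaldehyde; 2 ethyl 2-[bis(2,2,2-trifluoroethoxy)phosphoryl]propanoate
Product: 3 ethyl (Z)-4-[(tert-butyldimethylsilyl)oxy]-2-methylbut-2-enoate
Conditions: KN(SiMe3)2, 18-crown-6, THF, −78 °C
Reagents that add atoms: none
Why: Still–Gennari olefination, in which the electron-poor phosphonate under dissociating conditions should give the (Z)-trisubstituted enoate kinetically and so fix the geometry of the future C3=C4 alkene.

Step 2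
Reactants: 3 ethyl (Z)-4-silyloxy-2-methylbut-2-enoate
Product: 4 (Z)-4-[(tert-butyldimethylsilyl)oxy]-2-methylbut-2-en-1-ol
Conditions: i-Bu2AlH, CH2Cl2, −78 °C
Reagents that add atoms: none
Why: 1,2-reduction of the enoate with i-Bu2AlH should give the allylic alcohol without touching the alkene geometry or the silyl ether.

Step 3
Reactants: 4 (Z)-allylic alcohol
Product: 5 (Z)-1-[(tert-butyldiphenylsilyl)oxy]-4-[(tert-butyldimethylsilyl)oxy]-2-methylbut-2-ene
Conditions: TBDPSCl, imidazole, DMF, 0 °C → rt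
Reagents that add atoms: tert-butyl(chloro)diphenylsilane CC(C)(C)[Si](Cl)(c1ccccc1)c1ccccc1
Why: Standard silylation; the robust TBDPS ether differentiates the two allylic termini.

Step 4
Reactants: 5 bis-silyl ether
Product: 6 (Z)-[(4-bromo-2-methylbut-2-en-1-yl)oxy](tert-butyl)diphenylsilane
Conditions: Ph3PBr2, CH2Cl2, 0 °C
Reagents that add atoms: dibromotriphenylphosphorane BrP(Br)(c1ccccc1)(c1ccccc1)c1ccccc1
Why: Appel-type silyl ether to bromide exchange, in which the primary allylic TBS ether should be converted by SN2 through an alkoxyphosphonium salt while the bulkier TBDPS ether survives.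

Step 5
Reactants: 7 (Z)-3-methylpent-2-en-4-yn-1-ol
Product: 8 (Z)-tert-butyldimethyl[(3-methylpent-2-en-4-yn-1-yl)oxy]silane
Conditions: TBSCl, imidazole, CH2Cl2, 0 °C → rt
Reagents that add atoms: tert-butyl(chloro)dimethylsilane CC(C)(C)[Si](C)(C)Cl
Why: Standard silylation of the primary allylic alcohol; the (Z)-geometry of the future C7=C8 alkene is bought in.

Step 6
Reactants: 8 silylated enyne
Product: 9 (Z)-tert-butyldimethyl[(3-methylpenta-2,4-dien-1-yl)oxy]silane
Conditions: H2 (1 atm), Pd/CaCO3 poisoned with Pb(OAc)2, quinoline, hexane, rt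
Reagents that add atoms: none
Why: Semi-hydrogenation of the terminal alkyne on poisoned palladium should stop at the vinyl group and leave the trisubstituted (Z)-alkene untouched.

Step 7
Reactants: 9 (Z)-diene
Product: 11 (Z)-5-[(tert-butyldimethylsilyl)oxy]-3-methylpent-3-en-1-ol, via trialkylborane 10 (not isolated)
Conditions: 9-BBN, THF, 0 °C → rt; then NaOH, H2O2, 0 °C
Reagents that add atoms: 9-borabicyclo[3.3.1]nonane [H]B1C2CCCC1CCC2 (boron of 10); hydrogen peroxide OO
Why: Hydroboration–oxidation, in which 9-BBN should add anti-Markovnikov to the monosubstituted vinyl group far faster than to the trisubstituted alkene.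

Step 8
Reactants: 11 homoallylic alcohol
Product: 12 (Z)-tert-butyl[(5-iodo-3-methylpent-2-en-1-yl)oxy]dimethylsilane
Conditions: I2, PPh3, imidazole, CH2Cl2, 0 °C
Reagents that add atoms: iodine II
Why: Appel-type iodination of the primary alcohol under buffered conditions that leave the allylic silyl ether intact.

Step 9
Reactants: 13 (tributylstannyl)methanol; 14 4-methoxybenzyl chloride
Product: 15 tributyl{[(4-methoxybenzyl)oxy]methyl}stannane
Conditions: NaH, Bu4NI (cat.), THF/DMF, 0 °C → rt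
Reagents that add atoms: none
Why: Williamson etherification gives the tin precursor of a PMB-protected hydroxymethyl anion.

Step 10
Reactants: 16 1,4-dioxaspiro[4.5]decan-7-one; 17 (R)-1-amino-2-(methoxymethyl)pyrrolidine (RAMP)
Product: 18 RAMP hydrazone of 16
Conditions: neat, 60 °C, then removal of water in vacuo
Reagents that add atoms: none
Why: Condensation to the chiral hydrazone (Enders auxiliary), which leaves the ketal untouched.

Step 11
Reactants: 18 RAMP hydrazone; 6 (Z)-allylic bromide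
Product: 20 (8R)-8-alkylated RAMP hydrazone, via lithium azaenolate 19 (not isolated)
Conditions: LiN(i-Pr)2, THF, 0 °C; then 6, −95 → −78 °C
Reagents that add atoms: lithium diisopropylamide CC(C)N([Li])C(C)C (lithium of 19)
Why: Enders RAMP-hydrazone alkylation, in which deprotonation on the side away from the ketal gives a chelated azaenolate whose open face is attacked by the primary allylic bromide (SN2), setting C1 as R.

Step 12
Reactants: 20 alkylated hydrazone
Product: 21 (R)-8-[(Z)-4-[(tert-butyldiphenylsilyl)oxy]-3-methylbut-2-en-1-yl]-1,4-dioxaspiro[4.5]decan-7-one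
Conditions: CuCl2, THF/H2O (pH 7 buffer), rt
Reagents that add atoms: water O
Why: CuCl2-mediated hydrazone hydrolysis should release the ketone without epimerising the α-centre and without the ozone that the side-chain alkene would not tolerate.

Step 13
Reactants: 21 α-substituted ketone; 15 stannane
Product: 24 (R)-4-[(Z)-4-[(tert-butyldiphenylsilyl)oxy]-3-methylbut-2-en-1-yl]-3-{[(4-methoxybenzyl)oxy]methyl}cyclohex-2-en-1-one, via alkoxymethyllithium 22 (not isolated), via tertiary alcohol 23 (not isolated)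
Conditions: 15, n-BuLi, THF, −78 °C; add 21; then 2 M HCl, THF, rt
Reagents that add atoms: n-butyllithium [Li]CCCC (lithium of 22)
Why: Tin–lithium exchange gives an α-alkoxymethyllithium that adds 1,2 to the ketone, and acid then unmasks the 1,3-keto group and eliminates water to the conjugated enone (Stork–Danheiser-type enone synthesis), with the C1 centre untouched.

Step 14
Reactants: 24 enone; 25 5-bromo-2-methylpent-2-ene
Product: 27 (3S,4R)-silyl enol ether, via Grignard reagent 26 (not isolated)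
Conditions: 25, Mg, THF; then CuBr·SMe2 (cat.), Me3SiCl, HMPA, THF, −78 → −40 °C; Et3N quench
Reagents that add atoms: magnesium [Mg] (in 26); chlorotrimethylsilane C[Si](C)(C)Cl
Why: Copper-catalysed conjugate addition accelerated by Me3SiCl, in which the homoprenyl group should add axially anti to the C4 side chain of the enone, setting quaternary C15 as S and fixing the enolate regiochemistry as the silyl enol ether.

Step 15
Reactants: 27 silyl enol ether; 12 (Z)-homoallylic iodide
Product: 29 (2R,3S,4R)-2,3,3,4-tetrasubstituted cyclohexanone, via lithium enolate 28 (not isolated)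
Conditions: MeLi, THF, 0 °C; then 12, HMPA, −78 → 0 °C
Reagents that add atoms: methyllithium [Li]C (lithium of 28)
Why: Regiospecific enolate alkylation, in which the lithium enolate released from the silyl enol ether should be attacked axially on the face anti to the axial CH2OPMB group of the neighbouring quaternary carbon, setting C11 as R with its side chain trans to the C1 side chain.

Step 16
Reactants: 29 ketone
Product: 30 (6R,7S,8R)-ethylene ketal of 29
Conditions: Me3SiOCH2CH2OSiMe3, Me3SiOTf (cat.), CH2Cl2, −78 → −20 °C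
Reagents that add atoms: 1,2-bis(trimethylsilyloxy)ethane C[Si](C)(C)OCCO[Si](C)(C)C
Why: Aprotic silyl-triflate-catalysed ketalization at low temperature should mask the ketone without enolising the epimerisable C11 centre.

Step 17
Reactants: 30 ketal bis-silyl ether
Product: 31 C6 allylic alcohol (TBDPS ether retained)
Conditions: HF·pyridine, pyridine, THF, 0 °C
Reagents that add atoms: none
Why: Buffered fluoride desilylation removes the primary TBS ether selectively over the TBDPS ether and leaves ketal and PMB ether intact.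

Step 18
Reactants: 31 allylic alcohol
Product: 33 (Z)-allylic phenyl sulfone, via allylic bromide 32 (not isolated)
Conditions: CBr4, PPh3, 2,6-lutidine, CH2Cl2, 0 °C; then PhSO2Na, DMF, rt
Reagents that add atoms: carbon tetrabromide BrC(Br)(Br)Br (bromine of 32); sodium benzenesulfinate [Na+].[O-]S(=O)c1ccccc1
Why: Appel bromination followed by SN2 S-alkylation of the sulfinate at the primary carbon should install the sulfone with retention of the (Z)-alkene.

Step 19
Reactants: 33 sulfone TBDPS ether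
Product: 34 C5 allylic alcohol
Conditions: Bu4NF, THF, 0 °C → rt
Reagents that add atoms: none
Why: Fluoride desilylation frees the second allylic alcohol; sulfone, ketal and PMB ether are stable.

Step 20
Reactants: 34 hydroxy sulfone
Product: 35 bromo sulfone (macrocyclization precursor)
Conditions: CBr4, PPh3, CH2Cl2, −20 °C
Reagents that add atoms: carbon tetrabromide BrC(Br)(Br)Br
Why: Appel bromination gives the primary allylic bromide under neutral conditions without allylic transposition.

Step 21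
Reactants: 35 bromo sulfone
Product: 37 (1R,3Z,7Z,11R,15S)-6-(phenylsulfonyl) bicyclo[9.3.1]pentadeca-3,7-diene ketal, via potassium sulfonyl carbanion 36 (not isolated)
Conditions: KN(SiMe3)2, THF, −78 → 0 °C, slow addition of 35 (final 0.002 M)
Reagents that add atoms: potassium bis(trimethylsilyl)amide C[Si](C)(C)N([K])[Si](C)(C)C (potassium of 36)
Why: KN(SiMe3)2 deprotonates the allylic sulfone at C6 and the carbanion displaces the primary allylic bromide at C5 in an intramolecular SN2 alkylation, the classical sulfone-based allyl–allyl macrocyclization used for cembrane-type rings. The closure is 12-exo-tet: it forms the twelve-membered ring and with it the fourteen-membered circuit, so the bridged bicyclo[9.3.1] skeleton arises from a monocyclic precursor in one operation. The only new stereocentre is the sulfonyl-bearing C6, which is uncontrolled and is erased in step 22. The step needs α- rather than γ-alkylation of the sulfonyl allyl anion, SN2 rather than SN2′ at the bromide, retention of both (Z)-alkenes and ring closure rather than oligomerisation. These should be secured by charge localisation at the sulfonyl carbon, the unhindered primary bromide, the configurational stability of both allyl units at low temperature, and high dilution with slow addition. The two arms sit trans on C1 and C11 (one equatorial, one axial) and each (Z)-alkene turns its chain back towards the other, which should bring C5 and C6 within reach.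

Step 22
Reactants: 37 macrocyclic sulfone
Product: 38 (1R,3Z,7Z,11R,15S)-bicyclo[9.3.1]pentadeca-3,7-diene ketal
Conditions: PdCl2(dppp) (cat.), LiBHEt3, THF, 0 °C
Reagents that add atoms: none
Why: Palladium-catalysed reductive desulfonylation, in which zerovalent palladium ionises the allylic sulfone and hydride is delivered to the less substituted allyl terminus (C6), so the C7=C8 alkene should stay in place and (Z).

Step 23
Reactants: 38 ketal
Product: 39 (1R,3Z,7Z,11R,15S)-bicyclic C12 ketone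
Conditions: 1 M HCl, THF, rt
Reagents that add atoms: water O
Why: Mild acid hydrolysis of the dioxolane; PMB ether and the trisubstituted alkenes are stable to dilute acid at room temperature.

Step 24
Reactants: 39 ketone
Product: 40 (12S)-spiro-oxirane PMB ether
Conditions: Me3S+ I−, KN(SiMe3)2, THF, −10 → 0 °C
Reagents that add atoms: trimethylsulfonium iodide C[S+](C)C.[I-]
Why: Corey–Chaykovsky epoxidation, in which both axial approaches are blocked by an axial substituent on quaternary C15, so the methylene should enter equatorially on the face opposite the C10–C11 bond and place the oxirane oxygen syn to the C6–C10 arm (12S).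

Step 25
Reactants: 40 PMB ether
Product: 41 primary alcohol
Conditions: DDQ, CH2Cl2/pH 7 buffer, 0 °C
Reagents that add atoms: none
Why: Oxidative PMB cleavage under buffered neutral conditions spares the acid-sensitive oxirane and the alkenes.

Step 26
Reactants: 41 primary alcohol
Product: 42 target aldehyde
Conditions: Dess–Martin periodinane, NaHCO3, CH2Cl2, 0 °C → rt
Reagents that add atoms: none
Why: Buffered Dess–Martin oxidation of the neopentyl alcohol gives the non-enolisable aldehyde without opening the oxirane.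

**Compound list**

1 | 2-[(tert-butyldimethylsilyl)oxy]acetaldehyde | O=CCO[Si](C)(C)C(C)(C)C | starting material
2 | ethyl 2-[bis(2,2,2-trifluoroethoxy)phosphoryl]propanoate | CCOC(=O)C(C)P(=O)(OCC(F)(F)F)OCC(F)(F)F | starting material
3 | ethyl (Z)-4-[(tert-butyldimethylsilyl)oxy]-2-methylbut-2-enoate | CCOC(=O)/C(C)=C\CO[Si](C)(C)C(C)(C)C | intermediate
4 | (Z)-4-[(tert-butyldimethylsilyl)oxy]-2-methylbut-2-en-1-ol | OC/C(C)=C\CO[Si](C)(C)C(C)(C)C | intermediate
5 | (Z)-1-[(tert-butyldiphenylsilyl)oxy]-4-[(tert-butyldimethylsilyl)oxy]-2-methylbut-2-ene | CC(C)(C)[Si](c1ccccc1)(c1ccccc1)OC/C(C)=C\CO[Si](C)(C)C(C)(C)C | intermediate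
6 | (Z)-[(4-bromo-2-methylbut-2-en-1-yl)oxy](tert-butyl)diphenylsilane | BrC/C=C(/C)CO[Si](c1ccccc1)(c1ccccc1)C(C)(C)C | intermediate
7 | (Z)-3-methylpent-2-en-4-yn-1-ol | C#C/C(C)=C\CO | starting material
8 | (Z)-tert-butyldimethyl[(3-methylpent-2-en-4-yn-1-yl)oxy]silane | C#C/C(C)=C\CO[Si](C)(C)C(C)(C)C | intermediate
9 | (Z)-tert-butyldimethyl[(3-methylpenta-2,4-dien-1-yl)oxy]silane | C=C/C(C)=C\CO[Si](C)(C)C(C)(C)C | intermediate
10 | 9-[(Z)-5-[(tert-butyldimethylsilyl)oxy]-3-methylpent-3-en-1-yl]-9-borabicyclo[3.3.1]nonane | CC(C)(C)[Si](C)(C)OC/C=C(/C)CCB1C2CCCC1CCC2 | intermediate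
11 | (Z)-5-[(tert-butyldimethylsilyl)oxy]-3-methylpent-3-en-1-ol | OCC/C(C)=C\CO[Si](C)(C)C(C)(C)C | intermediate
12 | (Z)-tert-butyl[(5-iodo-3-methylpent-2-en-1-yl)oxy]dimethylsilane | ICC/C(C)=C\CO[Si](C)(C)C(C)(C)C | intermediate
13 | (tributylstannyl)methanol | CCCC[Sn](CCCC)(CCCC)CO | starting material
14 | 4-methoxybenzyl chloride | COc1ccc(CCl)cc1 | starting material
15 | tributyl{[(4-methoxybenzyl)oxy]methyl}stannane | CCCC[Sn](CCCC)(CCCC)COCc1ccc(OC)cc1 | intermediate
16 | 1,4-dioxaspiro[4.5]decan-7-one | O=C1CCCC2(C1)OCCO2 | starting material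
17 | (R)-1-amino-2-(methoxymethyl)pyrrolidine (RAMP) | COC[C@H]1CCCN1N | starting material
18 | (R)-N-(1,4-dioxaspiro[4.5]decan-7-ylidene)-2-(methoxymethyl)pyrrolidin-1-amine (C=N geometry not defined) | COC[C@H]1CCCN1N=C1CCCC2(C1)OCCO2 | intermediate
19 | lithium azaenolate of 18 (deprotonated at C8 of the spirocycle) | COC[C@H]1CCCN1N([Li])C1=CCCC2(C1)OCCO2 | intermediate
20 | (R)-N-{(8R)-8-[(Z)-4-[(tert-butyldiphenylsilyl)oxy]-3-methylbut-2-en-1-yl]-1,4-dioxaspiro[4.5]decan-7-ylidene}-2-(methoxymethyl)pyrrolidin-1-amine | COC[C@H]1CCCN1N=C1[C@@H](C/C=C(/C)CO[Si](c2ccccc2)(c2ccccc2)C(C)(C)C)CCC2(C1)OCCO2 | intermediate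
21 | (R)-8-[(Z)-4-[(tert-butyldiphenylsilyl)oxy]-3-methylbut-2-en-1-yl]-1,4-dioxaspiro[4.5]decan-7-one | O=C1[C@@H](C/C=C(/C)CO[Si](c2ccccc2)(c2ccccc2)C(C)(C)C)CCC2(C1)OCCO2 | intermediate
22 | {[(4-methoxybenzyl)oxy]methyl}lithium | [Li]COCc1ccc(OC)cc1 | intermediate
23 | (8R)-8-[(Z)-4-[(tert-butyldiphenylsilyl)oxy]-3-methylbut-2-en-1-yl]-7-{[(4-methoxybenzyl)oxy]methyl}-1,4-dioxaspiro[4.5]decan-7-ol (C7 epimers) | OC1(COCc2ccc(OC)cc2)[C@@H](C/C=C(/C)CO[Si](c2ccccc2)(c2ccccc2)C(C)(C)C)CCC2(C1)OCCO2 | intermediate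
24 | (R)-4-[(Z)-4-[(tert-butyldiphenylsilyl)oxy]-3-methylbut-2-en-1-yl]-3-{[(4-methoxybenzyl)oxy]methyl}cyclohex-2-en-1-one | O=C1C=C(COCc2ccc(OC)cc2)[C@@H](C/C=C(/C)CO[Si](c2ccccc2)(c2ccccc2)C(C)(C)C)CC1 | intermediate
25 | 5-bromo-2-methylpent-2-ene | CC(C)=CCCBr | starting material
26 | (4-methylpent-3-en-1-yl)magnesium bromide | CC(C)=CCC[Mg]Br | intermediate
27 | {[(3S,4R)-4-[(Z)-4-[(tert-butyldiphenylsilyl)oxy]-3-methylbut-2-en-1-yl]-3-{[(4-methoxybenzyl)oxy]methyl}-3-(4-methylpent-3-en-1-yl)cyclohex-1-en-1-yl]oxy}trimethylsilane | CC(C)=CCC[C@@]1(COCc2ccc(OC)cc2)C=C(O[Si](C)(C)C)CC[C@@H]1C/C=C(/C)CO[Si](c1ccccc1)(c1ccccc1)C(C)(C)C | intermediate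
28 | lithium enolate corresponding to 27 (O–Li in place of O–SiMe3) | CC(C)=CCC[C@@]1(COCc2ccc(OC)cc2)C=C(O[Li])CC[C@@H]1C/C=C(/C)CO[Si](c1ccccc1)(c1ccccc1)C(C)(C)C | intermediate
29 | (2R,3S,4R)-2-[(Z)-5-[(tert-butyldimethylsilyl)oxy]-3-methylpent-3-en-1-yl]-4-[(Z)-4-[(tert-butyldiphenylsilyl)oxy]-3-methylbut-2-en-1-yl]-3-{[(4-methoxybenzyl)oxy]methyl}-3-(4-methylpent-3-en-1-yl)cyclohexan-1-one | CC(C)=CCC[C@@]1(COCc2ccc(OC)cc2)[C@@H](CC/C(C)=C\CO[Si](C)(C)C(C)(C)C)C(=O)CC[C@@H]1C/C=C(/C)CO[Si](c1ccccc1)(c1ccccc1)C(C)(C)C | intermediate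
30 | (6R,7S,8R)-6-[(Z)-5-[(tert-butyldimethylsilyl)oxy]-3-methylpent-3-en-1-yl]-8-[(Z)-4-[(tert-butyldiphenylsilyl)oxy]-3-methylbut-2-en-1-yl]-7-{[(4-methoxybenzyl)oxy]methyl}-7-(4-methylpent-3-en-1-yl)-1,4-dioxaspiro[4.5]decane | CC(C)=CCC[C@@]1(COCc2ccc(OC)cc2)[C@@H](CC/C(C)=C\CO[Si](C)(C)C(C)(C)C)C2(OCCO2)CC[C@@H]1C/C=C(/C)CO[Si](c1ccccc1)(c1ccccc1)C(C)(C)C | intermediate
31 | (Z)-5-[(6R,7S,8R)-8-[(Z)-4-[(tert-butyldiphenylsilyl)oxy]-3-methylbut-2-en-1-yl]-7-{[(4-methoxybenzyl)oxy]methyl}-7-(4-methylpent-3-en-1-yl)-1,4-dioxaspiro[4.5]decan-6-yl]-3-methylpent-2-en-1-ol | CC(C)=CCC[C@@]1(COCc2ccc(OC)cc2)[C@@H](CC/C(C)=C\CO)C2(OCCO2)CC[C@@H]1C/C=C(/C)CO[Si](c1ccccc1)(c1ccccc1)C(C)(C)C | intermediate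
32 | allylic bromide of 31 ((Z)-5-bromo-3-methylpent-3-en-1-yl side chain at C6 of the spirocycle) | CC(C)=CCC[C@@]1(COCc2ccc(OC)cc2)[C@@H](CC/C(C)=C\CBr)C2(OCCO2)CC[C@@H]1C/C=C(/C)CO[Si](c1ccccc1)(c1ccccc1)C(C)(C)C | intermediate
33 | (6R,7S,8R)-8-[(Z)-4-[(tert-butyldiphenylsilyl)oxy]-3-methylbut-2-en-1-yl]-7-{[(4-methoxybenzyl)oxy]methyl}-6-[(Z)-3-methyl-5-(phenylsulfonyl)pent-3-en-1-yl]-7-(4-methylpent-3-en-1-yl)-1,4-dioxaspiro[4.5]decane | CC(C)=CCC[C@@]1(COCc2ccc(OC)cc2)[C@@H](CC/C(C)=C\CS(=O)(=O)c2ccccc2)C2(OCCO2)CC[C@@H]1C/C=C(/C)CO[Si](c1ccccc1)(c1ccccc1)C(C)(C)C | intermediate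
34 | (Z)-4-[(6R,7S,8R)-7-{[(4-methoxybenzyl)oxy]methyl}-6-[(Z)-3-methyl-5-(phenylsulfonyl)pent-3-en-1-yl]-7-(4-methylpent-3-en-1-yl)-1,4-dioxaspiro[4.5]decan-8-yl]-2-methylbut-2-en-1-ol | CC(C)=CCC[C@@]1(COCc2ccc(OC)cc2)[C@@H](CC/C(C)=C\CS(=O)(=O)c2ccccc2)C2(OCCO2)CC[C@@H]1C/C=C(/C)CO | intermediate
35 | (6R,7S,8R)-8-[(Z)-4-bromo-3-methylbut-2-en-1-yl]-7-{[(4-methoxybenzyl)oxy]methyl}-6-[(Z)-3-methyl-5-(phenylsulfonyl)pent-3-en-1-yl]-7-(4-methylpent-3-en-1-yl)-1,4-dioxaspiro[4.5]decane | CC(C)=CCC[C@@]1(COCc2ccc(OC)cc2)[C@@H](CC/C(C)=C\CS(=O)(=O)c2ccccc2)C2(OCCO2)CC[C@@H]1C/C=C(/C)CBr | intermediate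
36 | potassium salt of the α-sulfonyl allyl carbanion of 35 | [K+].CC(C)=CCC[C@@]1(COCc2ccc(OC)cc2)[C@@H](CC/C(C)=C\[CH-]S(=O)(=O)c2ccccc2)C2(OCCO2)CC[C@@H]1C/C=C(/C)CBr | intermediate
37 | (1R,3Z,7Z,11R,15S)-15-{[(4-methoxybenzyl)oxy]methyl}-4,8-dimethyl-15-(4-methylpent-3-en-1-yl)-6-(phenylsulfonyl)spiro[bicyclo[9.3.1]pentadeca-3,7-diene-12,2'-[1,3]dioxolane] (C6 epimers) | CC(C)=CCC[C@]1(COCc3ccc(OC)cc3)[C@H]2C/C=C(/C)CC(S(=O)(=O)c3ccccc3)/C=C(/C)CC[C@H]1C1(OCCO1)CC2 | intermediate
38 | (1R,3Z,7Z,11R,15S)-15-{[(4-methoxybenzyl)oxy]methyl}-4,8-dimethyl-15-(4-methylpent-3-en-1-yl)spiro[bicyclo[9.3.1]pentadeca-3,7-diene-12,2'-[1,3]dioxolane] | CC(C)=CCC[C@]1(COCc3ccc(OC)cc3)[C@H]2C/C=C(/C)CC/C=C(/C)CC[C@H]1C1(OCCO1)CC2 | intermediate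
39 | (1R,3Z,7Z,11R,15S)-15-{[(4-methoxybenzyl)oxy]methyl}-4,8-dimethyl-15-(4-methylpent-3-en-1-yl)bicyclo[9.3.1]pentadeca-3,7-dien-12-one | CC(C)=CCC[C@]1(COCc3ccc(OC)cc3)[C@H]2C/C=C(/C)CC/C=C(/C)CC[C@H]1C(=O)CC2 | intermediate
40 | (1R,3Z,7Z,11R,12S,15S)-15-{[(4-methoxybenzyl)oxy]methyl}-4,8-dimethyl-15-(4-methylpent-3-en-1-yl)spiro[bicyclo[9.3.1]pentadeca-3,7-diene-12,2'-oxirane] | CC(C)=CCC[C@]1(COCc3ccc(OC)cc3)[C@H]2C/C=C(/C)CC/C=C(/C)CC[C@H]1[C@@]1(CC2)CO1 | intermediate
41 | [(1R,3Z,7Z,11R,12S,15S)-4,8-dimethyl-15-(4-methylpent-3-en-1-yl)spiro[bicyclo[9.3.1]pentadeca-3,7-diene-12,2'-oxiran]-15-yl]methanol | CC(C)=CCC[C@]1(CO)[C@H]2C/C=C(/C)CC/C=C(/C)CC[C@H]1[C@@]1(CC2)CO1 | intermediate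
42 | (1R,3Z,7Z,11R,12S,15S)-4,8-dimethyl-15-(4-methylpent-3-en-1-yl)spiro[bicyclo[9.3.1]pentadeca-3,7-diene-12,2'-oxirane]-15-carbaldehyde | CC(C)=CCC[C@]1(C=O)[C@H]2C/C=C(/C)CC/C=C(/C)CC[C@H]1[C@@]1(CC2)CO1 | target

**Summary**

Total step count: 26.
Longest linear sequence: 20 steps (steps 1–4, then 11–26).

**Steps most likely to fail**

Step 15. The SN2 reaction of the hindered enolate 28 with the unactivated iodide 12, next to a quaternary carbon, may be slower than proton transfer between enolate and product. Enolate equilibration to the other α-carbon, O-alkylation or simple return of the parent ketone would then take over. The fallback sets out from 27 and comes back at 29. The same enolate 28 (MeLi, THF) is intercepted at −78 °C by the far more reactive aldehyde (Z)-5-[(tert-butyldimethylsilyl)oxy]-3-methylpent-3-enal F1, made from 11 with Dess–Martin periodinane, to give the β-hydroxy ketone F2 by aldol addition with the same facial preference. F2 is converted with 1,1'-thiocarbonyldiimidazole into the imidazole-1-carbothioate F3, and Barton–McCombie deoxygenation (Bu3SnH, AIBN, toluene, 80 °C) returns 29.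

Step 21. Ring closure may lose to intermolecular alkylation (oligomers), or the carbanion may act as a base on the allylic bromide (1,4-elimination to a diene).

Step 24. The methylene may be delivered to the wrong face of the C12 ketone, or enolisation may epimerise C11 before addition.

Further compounds
F1 | step 15 | (Z)-5-[(tert-butyldimethylsilyl)oxy]-3-methylpent-3-enal | O=CC/C(C)=C\CO[Si](C)(C)C(C)(C)C
F2 | step 15 | aldol adduct: 29 carrying a hydroxyl group on the side-chain carbon attached to C2 of the cyclohexanone (carbinol epimers) | CC(C)=CCC[C@@]1(COCc2ccc(OC)cc2)[C@@H](C(O)C/C(C)=C\CO[Si](C)(C)C(C)(C)C)C(=O)CC[C@@H]1C/C=C(/C)CO[Si](c1ccccc1)(c1ccccc1)C(C)(C)C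
F3 | step 15 | O-(imidazole-1-carbothioyl) derivative of F2 | CC(C)=CCC[C@@]1(COCc2ccc(OC)cc2)[C@@H](C(OC(=S)n2ccnc2)C/C(C)=C\CO[Si](C)(C)C(C)(C)C)C(=O)CC[C@@H]1C/C=C(/C)CO[Si](c1ccccc1)(c1ccccc1)C(C)(C)C
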